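**Retrosynthetic overview**

- The ester C–O bond is cut first. This gives (2E,6S)-6-hydroxy-2,6-dimethylocta-2,7-dienoic acid, made from (S)-linalool by oxidation of the E-methyl group of its prenyl end, and a naphthoquinone neopentyl alcohol.
- The strategy rests on the quinone ring of that alcohol: carbonyl carbons C1 and C4 on the benzo ring, C2 carrying the CH2–C(CH3)2–CH2O chain and C3 the enolic OH. This is the oxidation pattern of a 2-substituted 1-tetralone taken to its highest level, so C4=O and C3–OH are installed by aerobic oxidation of a tetralone-derived precursor.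
- The C2–CH2 bond to the side chain comes from a crossed aldol condensation of 1-tetralone with 3-silyloxy-2,2-dimethylpropanal, which cannot enolise because its α-carbon is quaternary.
- No ring is formed in the route: both carbocycles are bought as 1-tetralone and only its saturated ring changes oxidation level. Order: side-chain aldehyde, aldol condensation, aerobic cascade, desilylation, esterification.

Key step: step 4

Remark: the only stereocentre (C6 of the acyl chain, S) is taken from (S)-linalool, assumed to be available in high enantiomeric purity; no step of the route touches that carbon.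

**Route**

Step 1
Reactants: 1 2,2-dimethylpropane-1,3-diol
Product: 2 3-[(tert-butyldimethylsilyl)oxy]-2,2-dimethylpropan-1-ol
Conditions: NaH (1.0 equiv), THF, 0 °C to rt; then TBSCl (1.0 equiv), rt
Reagents that add atoms: tert-butyldimethylsilyl chloride, CC(C)(C)[Si](C)(C)Cl
Why: O-silylation of a symmetrical diol through its sparingly soluble monosodium alkoxide, which should stop cleanly at the mono-ether.

Step 2
Reactants: 2 3-[(tert-butyldimethylsilyl)oxy]-2,2-dimethylpropan-1-ol
Product: 3 3-[(tert-butyldimethylsilyl)oxy]-2,2-dimethylpropanal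
Conditions: (COCl)2, DMSO, CH2Cl2, −78 °C; then Et3N, −78 °C to rt
Reagents that add atoms: none
Why: Swern oxidation of a primary neopentyl alcohol to an aldehyde that has no α-hydrogen, so it can neither enolise nor over-oxidise, and the silyl ether is untouched.

Step 3
Reactants: 4 1-tetralone; 3 3-[(tert-butyldimethylsilyl)oxy]-2,2-dimethylpropanal
Product: 5 (E)-2-[3-(tert-butyldimethylsilyloxy)-2,2-dimethylpropylidene]-3,4-dihydronaphthalen-1(2H)-one
Conditions: KOH (1.2 equiv), EtOH, rt to 50 °C, N2
Reagents that add atoms: none
Why: Claisen–Schmidt (crossed aldol) condensation in which only the tetralone can enolise; E1cB dehydration gives the conjugated enone, and the E isomer with the bulky group away from the carbonyl is the thermodynamic one, while exclusion of air prevents early autoxidation.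

Step 4
Reactants: 5 (E)-2-[3-(tert-butyldimethylsilyloxy)-2,2-dimethylpropylidene]-3,4-dihydronaphthalen-1(2H)-one
Product: 10 2-[3-(tert-butyldimethylsilyloxy)-2,2-dimethylpropyl]-3-hydroxynaphthalene-1,4-dione, via potassium 2-alkyl-1-naphtholate 6 (not isolated), via 4-hydroperoxy-2-alkylnaphthalen-1(4H)-one 7 (not isolated), via 2-alkyl-1,4-naphthoquinone 8 (not isolated), via 2-alkyl-1,4-naphthoquinone 2,3-epoxide 9 (not isolated)
Conditions: KOtBu (4 equiv), DMSO/tBuOH (4:1), rt, Ar; then O2 (1 atm), rt; aq. HCl work-up
Reagents that add atoms: dioxygen, O=O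
Why: Under argon, tert-butoxide in DMSO removes a C3–H of 5 (an allylic, cross-conjugated position that needs this stronger medium), reprotonation at the exocyclic carbon moves the alkene into the ring, and loss of the now vinylogous C4–H aromatises the ring to naphtholate 6, a change driven by aromaticity and by relief of the strain between the quaternary carbon and C3H2. Once O2 is admitted, 6 is oxygenated at its free para carbon (tetralone C4) to peroxide 7, which loses hydroxide in a Kornblum–DeLaMare-type collapse to quinone 8; hydroperoxide anion formed in the medium then adds to the only unsubstituted quinone carbon (tetralone C3) in a Weitz–Scheffer epoxidation to give 9, and base-induced opening of the epoxide from its single C–H gives the anion of 10, protonated on work-up. The closest known reactions are the tert-butoxide/O2 autoxidation of 1-tetralones and of 2-alkyl-1-naphthols to 2-hydroxy-1,4-naphthoquinones and the base-mediated isomerisation of 2-ylidene-1-tetralones to 1-naphthols, here run in one flask. No ring is closed and no stereocentre is created (7 and 9 are racemic transients). Only site selectivity is needed, and the substrate fixes it: the 2-alkyl group leaves C4 as the sole para position and C3 as the sole quinone C–H, the side-chain carbon next to the alkene is quaternary so the double bond cannot drift into the chain, and the neopentyl silyl ether is inert to tert-butoxide. Completing the aromatisation before oxygen is admitted keeps peroxide away from the exocyclic enone.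

Step 5
Reactants: 10 2-[3-(tert-butyldimethylsilyloxy)-2,2-dimethylpropyl]-3-hydroxynaphthalene-1,4-dione
Product: 11 2-hydroxy-3-(3-hydroxy-2,2-dimethylpropyl)naphthalene-1,4-dione
Conditions: HF (48% aq.), MeCN, 0 °C to rt
Reagents that add atoms: none
Why: Fluoride-driven cleavage of a primary silyl ether in a mildly acidic medium, which keeps the hydroxyquinone protonated and away from base-induced degradation; no acid-sensitive group is present at this stage.

Step 6
Reactants: 12 (S)-linalool
Product: 13 (2E,6S)-6-hydroxy-2,6-dimethylocta-2,7-dienal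
Conditions: SeO2 (1.2 equiv), 1,4-dioxane/EtOH (9:1), 80 °C
Reagents that add atoms: selenium dioxide, O=[Se]=O
Why: Riley allylic oxidation (ene reaction, then [2,3]-sigmatropic shift and further oxidation) takes the E-methyl group of the trisubstituted alkene to the E-enal; the vinyl group has no allylic hydrogen and the tertiary carbinol carbon is not involved, so its configuration is kept.

Step 7
Reactants: 13 (2E,6S)-6-hydroxy-2,6-dimethylocta-2,7-dienal
Product: 14 (2E,6S)-6-hydroxy-2,6-dimethylocta-2,7-dienoic acid
Conditions: NaClO2, NaH2PO4, 2-methyl-2-butene, tBuOH/H2O, 0 °C to rt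
Reagents that add atoms: sodium chlorite, [Na+].[O-]Cl=O
Why: Pinnick oxidation converts the enal to the acid under buffered conditions without moving the double bond, and the alkene scavenger protects the vinyl group and the tertiary allylic alcohol from hypochlorous acid.

Step 8
Reactants: 11 2-hydroxy-3-(3-hydroxy-2,2-dimethylpropyl)naphthalene-1,4-dione; 14 (2E,6S)-6-hydroxy-2,6-dimethylocta-2,7-dienoic acid
Product: 15 3-(3-hydroxy-1,4-dioxo-1,4-dihydronaphthalen-2-yl)-2,2-dimethylpropyl (2E,6S)-6-hydroxy-2,6-dimethylocta-2,7-dienoate
Conditions: DCC (1.2 equiv), DMAP (0.2 equiv), CH2Cl2, 0 °C to rt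
Reagents that add atoms: none
Why: Steglich esterification in which the primary hydroxyl is the only lasting acyl acceptor, because the tertiary allylic hydroxyl of 14 is too hindered and an O-acylated quinone enol is a vinylogous anhydride that DMAP returns to the acylpyridinium; the E-alkene and the C6 stereocentre are not touched.

**Compound list**

"Alkyl" in the short names of 6–9 stands for the 3-(tert-butyldimethylsilyloxy)-2,2-dimethylpropyl group.

1 | 2,2-dimethylpropane-1,3-diol | OCC(C)(C)CO | starting material
2 | 3-[(tert-butyldimethylsilyl)oxy]-2,2-dimethylpropan-1-ol | CC(C)(C)[Si](C)(C)OCC(C)(C)CO | intermediate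
3 | 3-[(tert-butyldimethylsilyl)oxy]-2,2-dimethylpropanal | CC(C)(C)[Si](C)(C)OCC(C)(C)C=O | intermediate
4 | 1-tetralone | O=C1CCCc2ccccc21 | starting material
5 | (E)-2-[3-(tert-butyldimethylsilyloxy)-2,2-dimethylpropylidene]-3,4-dihydronaphthalen-1(2H)-one | O=C1/C(=C/C(C)(C)CO[Si](C)(C)C(C)(C)C)CCc2ccccc21 | intermediate
6 | potassium 2-[3-(tert-butyldimethylsilyloxy)-2,2-dimethylpropyl]naphthalen-1-olate | CC(C)(C)[Si](C)(C)OCC(C)(C)Cc1ccc2ccccc2c1[O-].[K+] | intermediate
7 | 2-[3-(tert-butyldimethylsilyloxy)-2,2-dimethylpropyl]-4-hydroperoxynaphthalen-1(4H)-one (racemic) | CC(C)(C)[Si](C)(C)OCC(C)(C)CC1=CC(OO)c2ccccc2C1=O | intermediate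
8 | 2-[3-(tert-butyldimethylsilyloxy)-2,2-dimethylpropyl]naphthalene-1,4-dione | CC(C)(C)[Si](C)(C)OCC(C)(C)CC1=CC(=O)c2ccccc2C1=O | intermediate
9 | 2-[3-(tert-butyldimethylsilyloxy)-2,2-dimethylpropyl]-2,3-epoxy-2,3-dihydronaphthalene-1,4-dione (racemic) | CC(C)(C)[Si](C)(C)OCC(C)(C)CC12OC1C(=O)c1ccccc1C2=O | intermediate
10 | 2-[3-(tert-butyldimethylsilyloxy)-2,2-dimethylpropyl]-3-hydroxynaphthalene-1,4-dione | CC(C)(C)[Si](C)(C)OCC(C)(C)CC1=C(O)C(=O)c2ccccc2C1=O | intermediate
11 | 2-hydroxy-3-(3-hydroxy-2,2-dimethylpropyl)naphthalene-1,4-dione | OCC(C)(C)CC1=C(O)C(=O)c2ccccc2C1=O | intermediate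
12 | (S)-linalool, (3S)-3,7-dimethylocta-1,6-dien-3-ol | C=C[C@@](C)(O)CCC=C(C)C | starting material
13 | (2E,6S)-6-hydroxy-2,6-dimethylocta-2,7-dienal | C=C[C@@](C)(O)CC/C=C(\C)C=O | intermediate
14 | (2E,6S)-6-hydroxy-2,6-dimethylocta-2,7-dienoic acid | C=C[C@@](C)(O)CC/C=C(\C)C(=O)O | intermediate
15 | 3-(3-hydroxy-1,4-dioxo-1,4-dihydronaphthalen-2-yl)-2,2-dimethylpropyl (2E,6S)-6-hydroxy-2,6-dimethylocta-2,7-dienoate | C=C[C@@](C)(O)CC/C=C(\C)C(=O)OCC(C)(C)CC1=C(O)C(=O)c2ccccc2C1=O | target

**Step count and risks**

Total step count: 8. Longest linear sequence: 6 steps (steps 1, 2, 3, 4, 5, 8); the acid branch (steps 6, 7) joins at step 8.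

Steps most likely to fail:

1. Step 4. The alkene migration may be incomplete when oxygen is admitted, because the C3 carbanion is not stabilised by the carbonyl; peroxide would then epoxidise the remaining exocyclic enone. The hydroxyquinone anion may also be degraded by oxidative ring cleavage on long exposure to base and oxygen, and hydroxide formed in the flask may remove part of the silyl group. Fallback: from 5, the exocyclic alkene is hydrogenated (H2, 1 atm, Pd/C, EtOAc, rt) to 2-[3-(tert-butyldimethylsilyloxy)-2,2-dimethylpropyl]-3,4-dihydronaphthalen-1(2H)-one F1 (racemic). Its C2–H and benzylic C4–H positions are directly open to base, so the established tert-butoxide/O2 autoxidation of 2-alkyl-1-tetralones (KOtBu, tBuOH, O2, rt, acidic work-up) should give the hydroxyquinone without any alkene migration. The route is rejoined at 10.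

2. Step 8. Acylation may take place at the quinone enol oxygen in competition with the neopentyl hydroxyl, and the slow-reacting α-branched enoic acid may be lost to N-acylurea formation. Fallback: from 11 and 14, both hydroxyl groups are acylated on purpose with an excess of 14 (2.5 equiv, DCC, DMAP, CH2Cl2) to give 3-{3-[(2E,6S)-6-hydroxy-2,6-dimethylocta-2,7-dienoyloxy]-1,4-dioxo-1,4-dihydronaphthalen-2-yl}-2,2-dimethylpropyl (2E,6S)-6-hydroxy-2,6-dimethylocta-2,7-dienoate F2. Its quinone enol ester, a vinylogous anhydride, is then hydrolysed selectively (aq. NaHCO3, THF, rt) while the hindered alkyl enoate stays. This returns the route to 15 and gives back one equivalent of 14.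

3. Step 3. Addition of the enolate to the hindered neopentyl aldehyde may be slow and reversible, the aldehyde may be consumed by Cannizzaro disproportionation, and the silyl ether may be lost in warm alcoholic hydroxide. Fallback: from 4 and 3, the lithium enolate of 4 (LDA, THF, −78 °C) is added to 3 to give 2-[3-(tert-butyldimethylsilyloxy)-1-hydroxy-2,2-dimethylpropyl]-3,4-dihydronaphthalen-1(2H)-one F3 (diastereomer mixture, of no consequence). Mesylation (MsCl, Et3N, CH2Cl2, 0 °C) gives 3-(tert-butyldimethylsilyloxy)-2,2-dimethyl-1-(1-oxo-1,2,3,4-tetrahydronaphthalen-2-yl)propyl methanesulfonate F4, and DBU (toluene, rt to 60 °C) eliminates it to the E-enone. The route is rejoined at 5.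

Further compounds
F1 | step 4 | 2-[3-(tert-butyldimethylsilyloxy)-2,2-dimethylpropyl]-3,4-dihydronaphthalen-1(2H)-one (racemic) | O=C1C(CC(C)(C)CO[Si](C)(C)C(C)(C)C)CCc2ccccc21
F2 | step 8 | 3-{3-[(2E,6S)-6-hydroxy-2,6-dimethylocta-2,7-dienoyloxy]-1,4-dioxo-1,4-dihydronaphthalen-2-yl}-2,2-dimethylpropyl (2E,6S)-6-hydroxy-2,6-dimethylocta-2,7-dienoate | C=C[C@@](C)(O)CC/C=C(\C)C(=O)OCC(C)(C)CC1=C(OC(=O)/C(C)=C/CC[C@](C)(O)C=C)C(=O)c2ccccc2C1=O
F3 | step 3 | 2-[3-(tert-butyldimethylsilyloxy)-1-hydroxy-2,2-dimethylpropyl]-3,4-dihydronaphthalen-1(2H)-one (diastereomer mixture) | O=C1C(C(O)C(C)(C)CO[Si](C)(C)C(C)(C)C)CCc2ccccc21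
F4 | step 3 | 3-(tert-butyldimethylsilyloxy)-2,2-dimethyl-1-(1-oxo-1,2,3,4-tetrahydronaphthalen-2-yl)propyl methanesulfonate (diastereomer mixture) | O=C1C(C(OS(C)(=O)=O)C(C)(C)CO[Si](C)(C)C(C)(C)C)CCc2ccccc21
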